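I was to read this flask at 6.0 h, so I first asked what could still be moving by then.

    catalyst intermediate C → free catalyst + product (k1 = 2320 /h)
    starting material + catalyst intermediate A ⇌ catalyst intermediate B (K2 = 151 /M, k2 = 4.52 × 10⁵ /M/h)
    precatalyst → free catalyst (k3 = 0.881 /h)
    coupling partner + free catalyst ⇌ catalyst intermediate A (K4 = 136 /M, k4 = 67400 /M/h)
    catalyst intermediate B → catalyst intermediate C (k5 = 81500 /h)
    crystals ⇌ product, rate k6*(cs6 - [product]) while solid is left; crystals form when [product] > cs6 (cs6 = 0.080 M, k6 = 19.9 /h)

starting material 0.25 M; coupling partner 0.800 equiv; precatalyst 0.05 mol%; time 6.0 h

1. amount of product and crystals together at 6.0 h, in percent of the starting material charged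
2. the change that raises the amount of product and crystals together at 6.0 h, in percent of the starting material charged most ("none" if none brings more than 2 percentage points) (Tuesday's / Friday's / Sunday's / Monday's / none)
3. amount of product and crystals together at 6.0 h, in percent of the starting material charged, after Sunday's

- Tuesday's: doubling the amount of precatalyst, all else as stated
- Friday's: doubling the solubility in step 6, all else as stated
- Sunday's: doubling the amount of coupling partner, all else as stated
- Monday's: doubling the dissolution coefficient of step 6, all else as stated

- what is said of product includes crystals
- crystals is a solid; its amount is given per volume of the solution
- run time (flask): 6.0 h

I followed one molecule of coupling partner round the catalyst, from short times to long. Bound in catalyst intermediate A, it goes on with starting material at 1.13 × 10⁵ /h at the starting [starting material], against 496 /h for falling off. In catalyst intermediate B it goes forward at 81500 /h against 2990 /h back, so it passes both forks at the first try with a chance of 96.0%. A molecule that slips back tries again, and the scheme shows it no side exit. In this flask coupling partner is the limiting reagent, so starting material is there for every molecule of it. Given time, its chance of ending as product is therefore one, and what counts is the stoichiometric ceiling, the smaller charge of the two reagents over the starting material charged: 80.0%.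

At the starting concentrations, release of product from catalyst intermediate C, at 2320 /h, is the rate-limiting step of the round. Slower than that, crystals exchange at 19.9 /h. Since 0.200 M of product exceeds the solubility, crystals should form, but both phases are counted. Slower still, precatalyst is released at 0.881 /h, a half-life of 0.79 h. Fully released, the catalyst turns over at most 0.290 M/h, so adding the mean wait for release to the time at that speed gives roughly 1.82 h, less than the 6.0 h allowed.

So I expected the flask to stop at 80.0%. Sunday's lifts the ceiling to 100%, and the other changes leave it where it stands, so my choice was Sunday's.

The forecast gave 80%, Sunday's and 100%, noting that “crystallisation only moves product between phases without changing the total”.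

The flask gave 80.0%, and Sunday's gave 100%, a gain of 20 percentage points, against 0 points for Tuesday's, 0 points for Friday's and 0 points for Monday's. At 3.00 h the flask already held 80.0% of product and crystals, with coupling partner at 0% of its charge. The ceiling of 80.0% and one comparison of 1.82 h with 6.0 h reached this number without any integration.

For the neighbour flask with 1.40 equiv of coupling partner, I reckoned a ceiling of 100%, with 28.6% of the coupling partner's charge left over. That flask gave 100%, with 29% of its coupling partner left.

The constants used here come from no measurement; no experiment stands behind them.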